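Slowness here comes in rungs, so order them from fastest to slowest and see what each leaves in the flask.

| flask | first end groups | second end groups | remark | time |
|---|---|---|---|---|
| spring | 26 mM | 1 equiv | run made earlier |  |
| winter | 13 mM | 1 equiv | run made earlier |  |
| summer | 20 mM | 1 equiv | run made earlier |  |
| ochre | 26 mM | 1.00 equiv (in portions, 3, over 8.0 h) | first portion at the start, last at 8.0 h | 12 h |
| amber | 26 mM (fed, over 8.0 h) | 1.00 equiv | all else is in the flask from the start; the feed brings no volume worth counting | 12 h |
| teal | 26 mM | 1.00 equiv (fed, over 8.0 h) | all else is in the flask from the start; the feed brings no volume worth counting | 12 h |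
| blue | 26 mM | 1.00 equiv | everything together at the start | 12 h |

- spring (time / h: links / %): 1.33: 55.8; 3.00: 66.4; 4.00: 68.7; 6.00: 72.9; 8.00: 76.3
- winter (time / h: links / %): 2.50: 48.3; 5.00: 57.7; 8.00: 63.1; 10.0: 65.6; 12.0: 65.9
- summer (time / h: links / %): 1.00: 45.1; 2.00: 55.0; 3.00: 60.5; 6.00: 68.5; 12.0: 74.0

(standard deviation of a reading: 0.5 percentage points)

- on the list of suspects stand: first end groups + second end groups -> links; first end groups + second end groups -> rings; first end groups <-> dormant form

* which flask leads in amount of links, in percent of the first end groups charged ("all alike" within 1.5 percentage points) (ochre / amber / teal / blue / all alike)
* how much links is there at the end, in percent of the first end groups charged: ochre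
* how much links is there at the end, in percent of the first end groups charged: amber
* how much links is there at the end, in percent of the first end groups charged: teal
* how much links is there at the end, in percent of the first end groups charged: blue

1. Take the fastest rung from the spring run: links reach 55.8% by 1.33 h, a pace far above that of the 7.6 percentage points gained between 4.00 h and 8.00 h.

2. Read that tail as my own guess: first end groups returning from the dormant form. Note that the feeds last 8.0 h, longer than the fast rung.

3. Read the slowest rung, the end level, from the winter run: it moves from 65.6% to 65.9%, inside the scatter, and stands lower than spring's 76.3%. Assume, then, that the ring step runs without feeling c(second end groups).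

4. Balance the second end groups: each one spent makes links or rings, and the links' share is c/(c + balance point), the ratio c/balance point being the selectivity factor. Summed from a charge p down to nothing, links are p minus balance point × ln(1 + p/balance point). Winter lacks 4.43 mM, which gives 2.30 mM: this is the balance point, the c(second end groups) at which both steps spend them equally fast. Winter is unfinished, so treat it as an upper reading.

5. Reckon the end levels, taking them as low estimates from that upper reading, and for ochre taking each portion as spent before the next. Blue's level is 77.8%. Amber spends the same charge, so reckon it at the same level, but 4.00 h remain after its feed. Ochre, in portions of 8.67 mM, is reckoned at 58.5%, lower than blue. Teal's feed cuts finer still. Commit to blue first, then amber, ochre and teal.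

The forecast led with amber, at ochre 64%, amber 83%, teal 61%, blue 82%, reasoning of amber that “first end groups always meet excess partner”.

The flasks give blue the lead: ochre 56.0%, amber 74.3%, teal 48.8%, blue 77.6%.

    first end groups + second end groups → links (k = 0.0230 M⁻¹ s⁻¹)
    first end groups + second end groups → rings, rate k2*[first end groups] as long as [second end groups] is above zero (k = 4.70 × 10⁻⁵ s⁻¹)
    first end groups ⇌ dormant form (K = 1.60, k = 3.70 × 10⁻⁴ s⁻¹)

Left until 120 h, amber holds 79.4% links and blue 79.4%, the shared level reckoned at 77.8%. Now take the neighbouring flask, blue with 0.250 equiv of second end groups, which makes them the limiting reagent at 6.50 mM against 26 mM of first end groups. The balance gives links 13.1% and rings 11.9% of the first end groups charged. At 12.0 h, the neighbouring flask holds links 13.8% and rings 11.2%, with the second end groups standing at 0%.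

The numbers in the tables were generated by integration for substances that don't exist; scatter was added.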